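**Retrosynthetic overview**

- Kushenol R ⇐ bis-MOM flavanone ⇐ 8-lavandulyl-4-silyloxyflavan (C4 oxidation, desilylation) ⇐ C8–C1'' Negishi coupling of an 8-bromoflavan with (S)-lavandulylzinc iodide.
- The strategy rests on O1, which bridges C8a of ring A and the C2 carbinol carbon. C2 is therefore set first as a secondary benzylic (S)-alcohol, and ring C (the only ring that is made) is closed at O1–C8a by Pd-catalysed etherification of a C8a aryl triflate. The C2–O bond is never broken and C4 waits as a silyl ether.
- The open-chain precursor comes from an aldol (C3–C4) between a ring-A aldehyde triflate (from 5-methoxyresorcinol) and the enolate of MOM-protected 2'-hydroxyacetophenone, then O-silylation and CBS reduction (C2).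
- The lavandulyl chain is attached only after ring closure. On C8 its isopropenyl group would sit homoallylic to the C8a–Pd bond and open a 5-exo Heck path; with H at C8 the triflate also has a single ortho substituent.
- (S)-Lavandulol comes from an Evans deconjugative prenylation; it becomes the 2''R chain because CH2–aryl ranks below isopropenyl. End game: TBAF, Dess–Martin oxidation, acidic MOM removal.

Key step: step 8

Remark: from the aldol product to the C4 oxidation all compounds are carried as mixtures of both C4 epimers, since C4 ends as the ketone. Atom labels follow the flavanone (O1, C2–C4, C4a, C5–C8, C8a; side chain C1'', C2'').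

**Route**

Step 1
Reactants: 1 5-methoxyresorcinol
Product: 3 2,4-dihydroxy-6-methoxybenzaldehyde, via aryl iminium chloride 2 (not isolated)
Conditions: POCl3, DMF, MeCN, 0 °C → rt; then H2O, 50 °C
Reagents that add atoms: N,N-dimethylformamide CN(C)C=O; water O
Why: Vilsmeier–Haack formylation, in which the chloroiminium ion should attack mainly one of the two equivalent carbons flanked by OH and OMe and para to the other OH, and hydrolysis of the iminium salt gives the aldehyde; the minor 2,6-dihydroxy-4-methoxy isomer is removed by crystallisation or chromatography.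

Step 2
Reactants: 3 2,4-dihydroxy-6-methoxybenzaldehyde
Product: 4 2-hydroxy-6-methoxy-4-(methoxymethoxy)benzaldehyde
Conditions: MOMCl (1.05 equiv), iPr2NEt, CH2Cl2, 0 °C
Reagents that add atoms: chloromethyl methyl ether COCCl
Why: Selective O-alkylation (MOM protection), because the 2-OH is held in a hydrogen bond to the aldehyde, so the free and more acidic 4-OH should react first.

Step 3
Reactants: 4 2-hydroxy-6-methoxy-4-(methoxymethoxy)benzaldehyde
Product: 5 2-formyl-3-methoxy-5-(methoxymethoxy)phenyl trifluoromethanesulfonate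
Conditions: Tf2O, pyridine, CH2Cl2, −20 → 0 °C
Reagents that add atoms: trifluoromethanesulfonic anhydride O=S(=O)(OS(=O)(=O)C(F)(F)F)C(F)(F)F
Why: O-Sulfonylation of the phenol turns the oxygen on the future C8a into the leaving group for the ring closure; the MOM ether and the aldehyde tolerate pyridine-buffered triflation in the cold.

Step 4
Reactants: 6 2'-hydroxyacetophenone
Product: 7 1-[2-(methoxymethoxy)phenyl]ethan-1-one
Conditions: MOMCl, iPr2NEt, CH2Cl2, 0 °C → rt
Reagents that add atoms: chloromethyl methyl ether COCCl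
Why: MOM protection of the phenol (O-alkylation) gives a ketone whose only acidic site is the methyl group and whose ether survives bases, borane, Pd(0) and fluoride.

Step 5
Reactants: 7 1-[2-(methoxymethoxy)phenyl]ethan-1-one, 5 2-formyl-3-methoxy-5-(methoxymethoxy)phenyl trifluoromethanesulfonate
Product: 9 racemic 2-{1-hydroxy-3-[2-(methoxymethoxy)phenyl]-3-oxopropyl}-3-methoxy-5-(methoxymethoxy)phenyl trifluoromethanesulfonate, via lithium enolate 8 (not isolated)
Conditions: LDA, THF, −78 °C; then 5, −78 °C; AcOH quench at −78 °C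
Reagents that add atoms: none
Why: Directed aldol addition of a preformed lithium enolate to a non-enolisable aldehyde forms C3–C4; the cold acidic quench prevents retro-aldol and dehydration, and the C4 configuration is irrelevant because C4 ends as the ketone.

Step 6
Reactants: 9 racemic aldol adduct
Product: 10 racemic 2-{1-(tert-butyldimethylsilyloxy)-3-[2-(methoxymethoxy)phenyl]-3-oxopropyl}-3-methoxy-5-(methoxymethoxy)phenyl trifluoromethanesulfonate
Conditions: TBSOTf, 2,6-lutidine, CH2Cl2, −78 → −40 °C
Reagents that add atoms: tert-butyldimethylsilyl trifluoromethanesulfonate CC(C)(C)[Si](C)(C)OS(=O)(=O)C(F)(F)F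
Why: Silylation of the hindered benzylic alcohol with the silyl triflate and a non-nucleophilic base removes the β-hydroxy ketone, which base would dehydrate or cleave by retro-aldol, at a temperature where the aryl MOM ethers are not attacked.

Step 7
Reactants: 10 racemic silyloxy ketone
Product: 11 2-{(3S)-1-(tert-butyldimethylsilyloxy)-3-hydroxy-3-[2-(methoxymethoxy)phenyl]propyl}-3-methoxy-5-(methoxymethoxy)phenyl trifluoromethanesulfonate (both epimers at the silyloxy carbon)
Conditions: (R)-Me-CBS (20 mol%), BH3·SMe2, THF, −20 °C; MeOH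
Reagents that add atoms: none
Why: Corey–Bakshi–Shibata reduction, in which the (R)-oxazaborolidine delivers hydride to the aryl ketone with the aryl group as the large and the CH2 group as the small substituent (the sense that gives (S)-1-phenylethanol from acetophenone), so C2 is set as S under reagent control in both C4 epimers; triflate, MOM and silyl ethers are inert to borane at −20 °C.

Step 8
Reactants: 11 (3S)-carbinol aryl triflate
Product: 12 (2S)-4-(tert-butyldimethylsilyloxy)-5-methoxy-7-(methoxymethoxy)-2-[2-(methoxymethoxy)phenyl]chromane (both C4 epimers)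
Conditions: RockPhos Pd G3 (5 mol%), Cs2CO3, toluene, 70 °C
Reagents that add atoms: none
Why: Monoligated Pd(0) inserts into the C8a–OTf bond, the C2 hydroxyl binds and is deprotonated by carbonate to a seven-membered aryl–Pd–alkoxide chelate, and C–O reductive elimination forms O1–C8a. This is the Buchwald–Hartwig-type intramolecular etherification of aryl (pseudo)halides by secondary alcohols, which is known to give chromans. Ring C closes as the six-membered ring by reductive elimination from that chelate. No stereocentre is made: the C2–O bond is never broken, so the S configuration from step 7 enters the ring with retention, and C4 is a spectator silyl ether. The step needs reductive elimination to beat β-hydride elimination from the benzylic alkoxide and attack of base at the triflate sulfur; this is secured by the bulky di-tert-butyl biaryl phosphine (no free cis site on Pd), the weak insoluble base, a triflate with only one ortho substituent, the silyl ether at C4 (no retro-aldol or dehydration) and the absence of any alkene near C8a, since the lavandulyl chain arrives only in step 15.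

Step 9
Reactants: 12 (2S)-4-silyloxyflavan
Product: 13 (2S)-8-bromo-4-(tert-butyldimethylsilyloxy)-5-methoxy-7-(methoxymethoxy)-2-[2-(methoxymethoxy)phenyl]chromane (both C4 epimers)
Conditions: NBS (1.0 equiv), NaHCO3, CH2Cl2/THF, −78 → −20 °C, dark
Reagents that add atoms: N-bromosuccinimide O=C1CCC(=O)N1Br
Why: Electrophilic aromatic bromination, for which C8 is the accessible ring-A position of a 5,7-dialkoxyflavan (C6 is shielded by the 5-OMe methyl, which the peri C4 substituent turns toward C6), as is known for NBS bromination of catechin-type ethers; ring B is far less activated and the bicarbonate buffer protects the acid-labile benzylic C4–O bond.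

Step 10
Reactants: 14 (4S)-4-benzyl-1,3-oxazolidin-2-one, 15 3-methylbut-2-enoyl chloride
Product: 17 (4S)-4-benzyl-3-(3-methylbut-2-enoyl)-1,3-oxazolidin-2-one, via N-lithio oxazolidinone 16 (not isolated)
Conditions: n-BuLi, THF, −78 °C; then 15, −78 → 0 °C
Reagents that add atoms: none
Why: N-Acylation of the lithiated Evans auxiliary with an acid chloride, a standard way to N-enoyl oxazolidinones.

Step 11
Reactants: 17 N-senecioyl oxazolidinone, 18 1-bromo-3-methylbut-2-ene (prenyl bromide)
Product: 20 (4S)-4-benzyl-3-[(2S)-5-methyl-2-(prop-1-en-2-yl)hex-4-enoyl]-1,3-oxazolidin-2-one, via sodium dienolate 19 (not isolated)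
Conditions: NaHMDS, THF, −78 °C; then 18, −78 → −40 °C
Reagents that add atoms: none
Why: Evans asymmetric alkylation in its deconjugative form, in which γ-deprotonation gives the chelated (Z)-dienolate and prenyl bromide attacks the α-carbon on the face opposite the benzyl group (the sense that gives the (R)-2-methylpent-4-enoyl imide from the propionyl imide), which sets the later C2'' as 2S in the imide and leaves the isopropenyl group.

Step 12
Reactants: 20 alkylated imide
Product: 21 (S)-lavandulol [(2S)-5-methyl-2-(prop-1-en-2-yl)hex-4-en-1-ol]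
Conditions: LiBH4, H2O (1 equiv), Et2O, 0 °C; aq. NaOH work-up
Reagents that add atoms: none
Why: Reductive cleavage of the N-acyl oxazolidinone with lithium borohydride gives the primary alcohol without touching the stereocentre or the alkenes and returns the auxiliary 14.

Step 13
Reactants: 21 (S)-lavandulol
Product: 22 (3S)-3-(iodomethyl)-2,6-dimethylhepta-1,5-diene [(S)-lavandulyl iodide]
Conditions: PPh3, I2, imidazole, CH2Cl2, 0 °C → rt
Reagents that add atoms: iodine II
Why: Garegg–Samuelsson (Appel-type) iodination, an SN2 displacement at the primary carbon that leaves the adjacent stereocentre and both alkenes untouched.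

Step 14
Reactants: 22 (S)-lavandulyl iodide
Product: 23 [(2S)-5-methyl-2-(prop-1-en-2-yl)hex-4-en-1-yl]zinc iodide (THF solution, titrated and used directly)
Conditions: Zn dust (activated with cat. BrCH2CH2Br and TMSCl), LiCl, THF, 40 °C
Reagents that add atoms: zinc [Zn]
Why: LiCl-promoted direct zinc insertion into a primary alkyl iodide gives the alkylzinc iodide with the β-stereocentre unaffected, since the transient primary radical has no fast cyclisation open to it (only 3-exo and 4-exo modes).

Step 15
Reactants: 13 (2S)-8-bromoflavan, 23 (S)-lavandulylzinc iodide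
Product: 24 (2S)-4-(tert-butyldimethylsilyloxy)-5-methoxy-7-(methoxymethoxy)-2-[2-(methoxymethoxy)phenyl]-8-[(2R)-5-methyl-2-(prop-1-en-2-yl)hex-4-en-1-yl]chromane (both C4 epimers)
Conditions: Pd(OAc)2 (5 mol%), SPhos (10 mol%), THF, 60 °C
Reagents that add atoms: none
Why: Negishi sp3–sp2 cross-coupling, in which a Pd/dialkylbiarylphosphine catalyst couples primary alkylzinc halides with di-ortho-substituted electron-rich aryl bromides faster than β-hydride elimination, forming C8–C1'' with C2'' unchanged in space (now R by CIP).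

Step 16
Reactants: 24 8-lavandulyl-4-silyloxyflavan
Product: 25 (2S)-5-methoxy-7-(methoxymethoxy)-2-[2-(methoxymethoxy)phenyl]-8-[(2R)-5-methyl-2-(prop-1-en-2-yl)hex-4-en-1-yl]chroman-4-ol (both C4 epimers)
Conditions: TBAF, THF, 0 °C → rt
Reagents that add atoms: none
Why: Fluoride-mediated desilylation frees the C4 alcohol under basic conditions that spare the acid-labile flavan-4-ol, the MOM ethers and the alkenes.

Step 17
Reactants: 25 flavan-4-ol
Product: 26 (2S)-5-methoxy-7-(methoxymethoxy)-2-[2-(methoxymethoxy)phenyl]-8-[(2R)-5-methyl-2-(prop-1-en-2-yl)hex-4-en-1-yl]chroman-4-one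
Conditions: Dess–Martin periodinane, NaHCO3, CH2Cl2, 0 °C → rt
Reagents that add atoms: none
Why: Dess–Martin oxidation of the secondary benzylic alcohol gives the C4 ketone under buffered neutral conditions, so the (2S)-flavanone is not exposed to base (ring opening to the chalcone) and both C4 epimers converge.

Step 18
Reactants: 26 bis-MOM flavanone
Product: 27 kushenol R [(2S)-7-hydroxy-2-(2-hydroxyphenyl)-5-methoxy-8-[(2R)-5-methyl-2-(prop-1-en-2-yl)hex-4-en-1-yl]chroman-4-one]
Conditions: 3 M aq. HCl, MeOH, 40 °C
Reagents that add atoms: none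
Why: Acid-catalysed acetal exchange with methanol removes both aryl MOM ethers; dilute acid at moderate temperature is chosen so that the flavanone does not ring-open and the free 7-OH does not add to the lavandulyl alkenes.

**Compound list**

1 | 5-methoxyresorcinol (5-methoxybenzene-1,3-diol) | COc1cc(O)cc(O)c1 | starting material
2 | N-[(2,4-dihydroxy-6-methoxyphenyl)methylidene]-N-methylmethanaminium chloride | COc1cc(O)cc(O)c1C=[N+](C)C.[Cl-] | intermediate
3 | 2,4-dihydroxy-6-methoxybenzaldehyde | COc1cc(O)cc(O)c1C=O | intermediate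
4 | 2-hydroxy-6-methoxy-4-(methoxymethoxy)benzaldehyde | COCOc1cc(O)c(C=O)c(OC)c1 | intermediate
5 | 2-formyl-3-methoxy-5-(methoxymethoxy)phenyl trifluoromethanesulfonate | COCOc1cc(OC)c(C=O)c(OS(=O)(=O)C(F)(F)F)c1 | intermediate
6 | 2'-hydroxyacetophenone | CC(=O)c1ccccc1O | starting material
7 | 1-[2-(methoxymethoxy)phenyl]ethan-1-one | CC(=O)c1ccccc1OCOC | intermediate
8 | lithium 1-[2-(methoxymethoxy)phenyl]ethen-1-olate | C=C(O[Li])c1ccccc1OCOC | intermediate
9 | 2-{1-hydroxy-3-[2-(methoxymethoxy)phenyl]-3-oxopropyl}-3-methoxy-5-(methoxymethoxy)phenyl trifluoromethanesulfonate (racemic) | COCOc1cc(OC)c(C(O)CC(=O)c2ccccc2OCOC)c(OS(=O)(=O)C(F)(F)F)c1 | intermediate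
10 | 2-{1-(tert-butyldimethylsilyloxy)-3-[2-(methoxymethoxy)phenyl]-3-oxopropyl}-3-methoxy-5-(methoxymethoxy)phenyl trifluoromethanesulfonate (racemic) | COCOc1cc(OC)c(C(O[Si](C)(C)C(C)(C)C)CC(=O)c2ccccc2OCOC)c(OS(=O)(=O)C(F)(F)F)c1 | intermediate
11 | 2-{(3S)-1-(tert-butyldimethylsilyloxy)-3-hydroxy-3-[2-(methoxymethoxy)phenyl]propyl}-3-methoxy-5-(methoxymethoxy)phenyl trifluoromethanesulfonate (both epimers at the silyloxy carbon) | COCOc1cc(OC)c(C(O[Si](C)(C)C(C)(C)C)C[C@H](O)c2ccccc2OCOC)c(OS(=O)(=O)C(F)(F)F)c1 | intermediate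
12 | (2S)-4-(tert-butyldimethylsilyloxy)-5-methoxy-7-(methoxymethoxy)-2-[2-(methoxymethoxy)phenyl]chromane (both C4 epimers) | COCOc1cc(OC)c2c(c1)O[C@H](c1ccccc1OCOC)CC2O[Si](C)(C)C(C)(C)C | intermediate
13 | (2S)-8-bromo-4-(tert-butyldimethylsilyloxy)-5-methoxy-7-(methoxymethoxy)-2-[2-(methoxymethoxy)phenyl]chromane (both C4 epimers) | COCOc1cc(OC)c2c(c1Br)O[C@H](c1ccccc1OCOC)CC2O[Si](C)(C)C(C)(C)C | intermediate
14 | (4S)-4-benzyl-1,3-oxazolidin-2-one | O=C1OC[C@H](Cc2ccccc2)N1 | starting material
15 | 3-methylbut-2-enoyl chloride | CC(C)=CC(=O)Cl | starting material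
16 | N-lithio-(4S)-4-benzyl-1,3-oxazolidin-2-one | O=C1OC[C@H](Cc2ccccc2)N1[Li] | intermediate
17 | (4S)-4-benzyl-3-(3-methylbut-2-enoyl)-1,3-oxazolidin-2-one | O=C1OC[C@H](Cc2ccccc2)N1C(=O)C=C(C)C | intermediate
18 | 1-bromo-3-methylbut-2-ene (prenyl bromide) | CC(C)=CCBr | starting material
19 | sodium (Z)-dienolate of 17 | O=C1OC[C@H](Cc2ccccc2)N1/C(O[Na])=C/C(C)=C | intermediate
20 | (4S)-4-benzyl-3-[(2S)-5-methyl-2-(prop-1-en-2-yl)hex-4-enoyl]-1,3-oxazolidin-2-one | O=C1OC[C@H](Cc2ccccc2)N1C(=O)[C@@H](CC=C(C)C)C(C)=C | intermediate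
21 | (S)-lavandulol, (2S)-5-methyl-2-(prop-1-en-2-yl)hex-4-en-1-ol | C=C(C)[C@H](CC=C(C)C)CO | intermediate
22 | (3S)-3-(iodomethyl)-2,6-dimethylhepta-1,5-diene | C=C(C)[C@H](CC=C(C)C)CI | intermediate
23 | [(2S)-5-methyl-2-(prop-1-en-2-yl)hex-4-en-1-yl]zinc iodide | C=C(C)[C@H](CC=C(C)C)C[Zn]I | intermediate
24 | (2S)-4-(tert-butyldimethylsilyloxy)-5-methoxy-7-(methoxymethoxy)-2-[2-(methoxymethoxy)phenyl]-8-[(2R)-5-methyl-2-(prop-1-en-2-yl)hex-4-en-1-yl]chromane (both C4 epimers) | C=C(C)[C@H](CC=C(C)C)Cc1c(OCOC)cc(OC)c2c1O[C@H](c1ccccc1OCOC)CC2O[Si](C)(C)C(C)(C)C | intermediate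
25 | (2S)-5-methoxy-7-(methoxymethoxy)-2-[2-(methoxymethoxy)phenyl]-8-[(2R)-5-methyl-2-(prop-1-en-2-yl)hex-4-en-1-yl]chroman-4-ol (both C4 epimers) | C=C(C)[C@H](CC=C(C)C)Cc1c(OCOC)cc(OC)c2c1O[C@H](c1ccccc1OCOC)CC2O | intermediate
26 | (2S)-5-methoxy-7-(methoxymethoxy)-2-[2-(methoxymethoxy)phenyl]-8-[(2R)-5-methyl-2-(prop-1-en-2-yl)hex-4-en-1-yl]chroman-4-one | C=C(C)[C@H](CC=C(C)C)Cc1c(OCOC)cc(OC)c2c1O[C@H](c1ccccc1OCOC)CC2=O | intermediate
27 | kushenol R, (2S)-7-hydroxy-2-(2-hydroxyphenyl)-5-methoxy-8-[(2R)-5-methyl-2-(prop-1-en-2-yl)hex-4-en-1-yl]chroman-4-one | C=C(C)[C@H](CC=C(C)C)Cc1c(O)cc(OC)c2c1O[C@H](c1ccccc1O)CC2=O | target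

**Step count and risks**

Total step count: 18. Longest linear sequence: 12 steps (steps 1, 2, 3, 5, 6, 7, 8, 9, 15, 16, 17, 18).

Steps most likely to fail:

1. Step 8 (ring closure). C–O reductive elimination may be too slow. Then β-hydride elimination from the palladium alkoxide would oxidise the carbinol (erasing C2) and reduce the arene, base could cleave the triflate at sulfur, or the silyl group could migrate from O4 to O2. The fallback sets out from 10 and comes back at 12; it closes ring C at the other C–O bond, O1–C2, with inversion. Ketone 10 is reduced with the (S)-oxazaborolidine and BH3·SMe2 to 2-{(3R)-1-(tert-butyldimethylsilyloxy)-3-hydroxy-3-[2-(methoxymethoxy)phenyl]propyl}-3-methoxy-5-(methoxymethoxy)phenyl trifluoromethanesulfonate F1. The aryl triflate is cleaved at sulfur with Et4NOH in dioxane to (1R)-3-(tert-butyldimethylsilyloxy)-3-[2-hydroxy-6-methoxy-4-(methoxymethoxy)phenyl]-1-[2-(methoxymethoxy)phenyl]propan-1-ol F2. A Mitsunobu reaction (PPh3, DIAD, THF, 0 °C) then lets the phenol displace the activated benzylic oxygen with inversion, which should give the (2S)-chroman 12.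

2. Step 9 (bromination). Substitution may not be site-selective (C6 or ring B competing with C8), or traces of HBr may ionise the benzylic C4–O bond. The fallback sets out from 12 and comes back at 24; it replaces electrophilic substitution by directed ortho-metalation. With n-BuLi/TMEDA in THF at −40 °C the C8 proton should be removed, since it lies between the OMOM group and the ring oxygen O1, whose in-plane lone pair points at C8, while the 5-OMe lone pair is turned away from C6. Quenching with iodine gives (2S)-4-(tert-butyldimethylsilyloxy)-8-iodo-5-methoxy-7-(methoxymethoxy)-2-[2-(methoxymethoxy)phenyl]chromane F3, which takes the place of 13 in the Negishi coupling with 23 and so gives 24.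

3. Step 15 (Negishi coupling). Transmetalation or reductive elimination at the doubly ortho-oxygenated bromide may be slow, which would lead to protodebromination or to β-hydride elimination and isomerisation of the alkyl chain on palladium. The fallback sets out from 13 and comes back at 24; it reverses the polarity and avoids an alkylpalladium. Bromine–lithium exchange on 13 (t-BuLi, THF, −78 °C) gives the 8-lithio-4-silyloxyflavan F4, and MgBr2·OEt2 converts it into the 8-(bromomagnesio)-4-silyloxyflavan F5. Copper-catalysed SN2 alkylation of this aryl Grignard reagent with iodide 22 (Li2CuCl4 cat., THF/NMP, 0 °C) should give 24.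

Further compounds
F1 | step 8 | 2-{(3R)-1-(tert-butyldimethylsilyloxy)-3-hydroxy-3-[2-(methoxymethoxy)phenyl]propyl}-3-methoxy-5-(methoxymethoxy)phenyl trifluoromethanesulfonate | COCOc1cc(OC)c(C(O[Si](C)(C)C(C)(C)C)C[C@@H](O)c2ccccc2OCOC)c(OS(=O)(=O)C(F)(F)F)c1
F2 | step 8 | (1R)-3-(tert-butyldimethylsilyloxy)-3-[2-hydroxy-6-methoxy-4-(methoxymethoxy)phenyl]-1-[2-(methoxymethoxy)phenyl]propan-1-ol | COCOc1cc(OC)c(C(O[Si](C)(C)C(C)(C)C)C[C@@H](O)c2ccccc2OCOC)c(O)c1
F3 | step 9 | (2S)-4-(tert-butyldimethylsilyloxy)-8-iodo-5-methoxy-7-(methoxymethoxy)-2-[2-(methoxymethoxy)phenyl]chromane | COCOc1cc(OC)c2c(c1I)O[C@H](c1ccccc1OCOC)CC2O[Si](C)(C)C(C)(C)C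
F4 | step 15 | (2S)-4-(tert-butyldimethylsilyloxy)-8-lithio-5-methoxy-7-(methoxymethoxy)-2-[2-(methoxymethoxy)phenyl]chromane | COCOc1cc(OC)c2c(c1[Li])O[C@H](c1ccccc1OCOC)CC2O[Si](C)(C)C(C)(C)C
F5 | step 15 | (2S)-8-(bromomagnesio)-4-(tert-butyldimethylsilyloxy)-5-methoxy-7-(methoxymethoxy)-2-[2-(methoxymethoxy)phenyl]chromane | COCOc1cc(OC)c2c(c1[Mg]Br)O[C@H](c1ccccc1OCOC)CC2O[Si](C)(C)C(C)(C)C
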